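# Proposed synthesis of CNP0296884.1 (21) by double Robinson annulation of a bis(arylacetaldehyde)

## The problem

The target 21 is a para-terphenyl whose central benzene ring is fully substituted: numbered C1 to C6, it carries the (S)-3-hydroxybutanoyloxy group on C1, free hydroxyls on C2 and C5, the 3-phenylpropanoyloxy group on C4 and a 4-hydroxyphenyl ring on each of C3 and C6, so the substituents form three para pairs. A synthesis has to tell the acylated oxygens (C1/C4) from the free ones (C2/C5) and then C1 from C4, because the two esters differ; an otherwise centrosymmetric core must be desymmetrised exactly once. The only stereocentre, the carbinol carbon of the hydroxybutanoate, is remote from everything else and can neither direct nor be directed, so it is best bought as the S enantiomer and carried through without breaking a bond to it and without base-induced loss of the beta oxygen. The two aryl esters are the fragile groups: hydroxide, alkoxides and amines cleave them, and each sits next to a hydroxyl in 21, so an O-to-O acyl shift becomes possible once the C2 and C5 hydroxyls are free. Those two hydroxyls together also form an air-sensitive hydroquinone. The biaryl bonds at C3 and C6 are each flanked by two oxygen-bearing carbons, which makes them awkward for cross-coupling. The enabling feature is that each outer ring is a phenol joined to C3 or C6 through the carbon para to its hydroxyl: its ipso carbon and one ortho carbon can start as the CH2 and CHO of an acetaldehyde arm on the central ring, and the other four carbons with the para oxygen can come from methyl vinyl ketone 9.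

## Retrosynthesis

**21 from 20.** The last step should only remove protecting groups. Five benzyl C–O bonds are cut: four phenolic and one on the side-chain carbinol. Hydrogenolysis is neutral, whereas the acid or fluoride needed for acetal or silyl groups would invite acyl shift or ester cleavage. Compound 20 has the full skeleton but no free hydroxyl, so it is stable to air and to chromatography. The forward step must cleave two hindered central ethers without moving either ester.

**20 from 16 and 19; 16 from 14 and 15.** The two acyl–oxygen bonds at C1 and C4 are cut. The esters come late because nothing before them (amine catalysis, hydroxide, carbonate alkylations) would spare an aryl ester. The desymmetrisation is placed here because every earlier intermediate profits from the inversion centre. The price is that the first acylation of the symmetric hydroquinone 14 is statistical. It is therefore done with the cheap achiral acid 15, and the chiral acid 19 is put on the single hydroxyl left in 16. Acid 19 comes from ethyl (S)-3-hydroxybutanoate 17 through its benzyl ether 18, so that the side-chain hydroxyl leaves in the final hydrogenolysis.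

**14 from 13 from 12.** Only protecting-group bonds are cut. The C1/C4 oxygens are held as methoxymethyl acetals and the C2/C5 oxygens and the outer phenols as benzyl ethers. Dilute acid then frees exactly the two oxygens to be acylated. The outer phenols of 12 must be benzylated (13) before the acetals come off, otherwise the unhindered outer hydroxyls would be acylated first.

**12 from 11.** Four hydrogens are added in the retrosynthetic sense, turning each outer phenol into a 4-substituted cyclohex-2-enone. This changes the two hindered biaryl bonds into aryl–C(sp3) bonds that enamine chemistry can make. The neighbouring cut, a double cross-coupling at C3/C6, would demand two couplings at positions that each carry two ortho oxygen substituents on a fully oxygenated ring. The forward dehydrogenation has to leave the benzyl ethers and acetals alone and place each hydroxyl para to the central ring, which the position of the carbonyl in 11 guarantees.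

**11 from 8 and two molecules of 9 (through 10).** In each outer ring the single bond between the ipso carbon and one ortho carbon is cut (Michael addition), and so is the double bond between the other ortho carbon and its meta neighbour (aldol condensation). The precursor is the dialdehyde 8, which contains only the central ring, plus the four-carbon commodity methyl vinyl ketone 9. Two rings and four skeletal bonds are removed in one operation. The forward reaction must alkylate each benzylic carbon once, without self-aldol of 8, and then close each keto aldehyde arm of 10 to a six-membered enone.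

**8 from 7; 7 from 6 from 5 from 4.** Each aldehyde carbon is traced to the internal carbon of an allyl group, which is cleaved at the C=C bond. Allyl is a masked acetaldehyde that survives alkylation and reduction. The oxygen pattern is sorted at the quinone stage. In 4 the C2/C5 oxygens are acidic enol hydroxyls and the C1/C4 oxygens are carbonyls. Benzylation (5), reduction (6) and acetal formation (7) therefore place the two protecting groups on the correct para pairs with no selectivity problem.

**4 from 3; 3 from 1 and two molecules of 2.** The C3–CH2 and C6–CH2 bonds are cut by a double retro-Claisen to the bis(allyl ether) 3. Its two O–allyl bonds are then cut, which leads to 2,5-dihydroxy-1,4-benzoquinone 1 and two molecules of allyl alcohol 2, one for each enol hydroxyl. All four central oxygens are present in 1, and no halogenation or metal-mediated coupling is needed to attach carbon to the two free ring positions. The forward etherification must put one allyl group on each enol oxygen and stop before the sigmatropic shift begins.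

## Roads not taken

**Alternative 1:** The central ring is opened at C1–C2 and traced to a four-membered ring, the 4-acyloxy-4-alkenylcyclobutenone A2. Heating A2 should open the four-membered ring electrocyclically; six-electron closure of the resulting ketene carbon onto the benzyloxy-bearing alkene terminus and tautomerisation would give the hydroquinone monoester A1, which is the same compound as 16. Its great merit is that the ketene oxygen emerges as a free phenol para to an oxygen that is already acylated. C1 and C4 are thus distinguished by the mechanism, where the chosen plan needs the statistical step 11. The route would probably also be shorter. Its weak points lie in making A2. Two successive organometallic carbonyl additions are needed, the second with an alkenyl metal that carries a beta-benzyloxy group. Such a reagent resists beta-elimination only when metal and alkoxy group are cis, and this geometry then points the benzyloxy group into the forming ring and slows the six-electron closure. The 3-phenylpropanoate must be put on a tertiary alkoxide and survive the thermolysis. An acyloxy group is a weaker outward-rotating donor than hydroxyl or silyloxy, so the sense of ring opening is less secure. In desymmetrisation and step count this road is better. The chosen plan sets against it commodity starting materials, no cryogenic organometallic chemistry, symmetric and easily analysed intermediates, and a statistical step whose other products can be recycled.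

**Alternative 2:** The central ring is cut at C3–C4 and C6–C1 into two molecules of 4-hydroxyphenylpyruvic acid A4. In the forward direction an adenylating quinone synthetase condenses them head to tail, as enzyme-bound thioesters, to atromentin A3. One operation would deliver the complete terphenyl with all six oxygens. A3 has the same enol/carbonyl differentiation that the chosen route builds at quinone 4, and perbenzylation followed by dithionite reduction of A3 would enter the chosen route at 14. In step count this is clearly superior. Its weakness is practical: it depends on an active, post-translationally primed multi-domain enzyme with cofactor supply, on dilute aqueous operation and on a poorly soluble product. It also still needs the statistical monoacylation afterwards. The chosen plan offers independence from a biocatalyst and ordinary scale-up in organic solvents, at the cost of about seven more steps to 14.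

**Alternative 3:** The C1–O and C4–O bonds are traced to C–C bonds: the diketone A6 carries the two acyl groups directly on C1 and C4. A peracid would add to both carbonyls and the central aryl would migrate twice (double Baeyer–Villiger oxidation), giving the pentabenzyl ether A5, which is the same compound as 20. The attraction is that the two different acyl groups are attached as ketones. They could in principle be introduced one after the other by carbon–carbon bond formation, not by statistical esterification, and the central ring needs only two oxygens at the start. The weak points are at the key step. Both carbonyls are flanked by a benzyloxy group and an aryl ring, so peracid addition will be slow. The substrate offers several electron-rich benzyloxyarenes to the peracid for ring oxidation. The beta-benzyloxy ketone can eliminate under the acidic conditions. Building hexasubstituted A6 is also unlikely to be shorter than the sequence to 16. Both roads end in the same penultimate compound, and Alternative 3 may avoid the statistical step. It stakes the chiral side chain and the whole skeleton on a late chemoselectivity question, whereas the chosen plan takes its main risk at step 7 on cheap material.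

Key step: step 7

Remark: 10 and 11 arise as mixtures of the meso and racemic diastereomers. The meso isomer is drawn for each, and the mixture is carried into step 8, where both centres are lost.

## Route

Step 1
Reactants: 1 2,5-dihydroxy-1,4-benzoquinone; 2 allyl alcohol (2 equiv)
Product: 3 2,5-bis(allyloxy)-1,4-benzoquinone
Conditions: 2 (30 equiv, serving as solvent), BF3·OEt2 (20 mol %), 3 Å molecular sieves, 60 °C
Reagents that add atoms: allyl alcohol (compound 2 taken from the solvent for the second allyl group), C=CCO
Why: Both hydroxyls of 1 are vinylogous carboxylic acids, so acid-catalysed exchange with the solvent alcohol (vinylogous Fischer esterification, as used for the dimethyl ether) should put one allyl group on each; two molecules of 2 are consumed and two of water are taken up by the sieves. The temperature is kept below that of the sigmatropic shift.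

Step 2
Reactants: 3 2,5-bis(allyloxy)-1,4-benzoquinone
Product: 4 3,6-diallyl-2,5-dihydroxy-1,4-benzoquinone
Conditions: toluene, 110 °C, argon
Reagents that add atoms: none
Why: Each allyl vinyl ether unit should undergo a Claisen rearrangement ([3,3]-sigmatropic shift) to the adjacent unsubstituted ring carbon, and enolisation of the resulting trione restores the hydroxyquinone. Both carbon arms are thus placed on C3 and C6 without a metal.

Step 3
Reactants: 4 3,6-diallyl-2,5-dihydroxy-1,4-benzoquinone
Product: 5 3,6-diallyl-2,5-bis(benzyloxy)-1,4-benzoquinone
Conditions: BnBr, K2CO3, DMF, rt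
Reagents that add atoms: benzyl bromide, BrCc1ccccc1
Why: Williamson-type O-alkylation of the vinylogous carboxylate; C-alkylation is blocked because both alpha carbons already carry an allyl group. The C2/C5 oxygens are capped while the C1/C4 oxygens are still carbonyls.

Step 4
Reactants: 5 3,6-diallyl-2,5-bis(benzyloxy)-1,4-benzoquinone
Product: 6 3,6-diallyl-2,5-bis(benzyloxy)benzene-1,4-diol
Conditions: Na2S2O4, THF–H2O, rt, argon
Reagents that add atoms: none
Why: Dithionite reduction of a quinone to its hydroquinone leaves alkenes and benzyl ethers untouched and frees only the C1/C4 oxygens; 6 is used at once because it reoxidises in air.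

Step 5
Reactants: 6 3,6-diallyl-2,5-bis(benzyloxy)benzene-1,4-diol
Product: 7 1,4-diallyl-2,5-bis(benzyloxy)-3,6-bis(methoxymethoxy)benzene
Conditions: NaH, MOMCl, DMF, 0 °C to rt, argon
Reagents that add atoms: chloromethyl methyl ether, COCCl
Why: Williamson etherification of the hindered bis(phenoxide) with a reactive alpha-chloro ether. The acetals are orthogonal to benzyl and stable to the oxidative, aminocatalytic and basic steps that follow.

Step 6
Reactants: 7 1,4-diallyl-2,5-bis(benzyloxy)-3,6-bis(methoxymethoxy)benzene
Product: 8 2,2'-[2,5-bis(benzyloxy)-3,6-bis(methoxymethoxy)-1,4-phenylene]diacetaldehyde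
Conditions: OsO4 (cat.), NaIO4, 2,6-lutidine, dioxane–H2O, rt
Reagents that add atoms: osmium tetroxide, O=[Os](=O)(=O)=O; sodium periodate, [Na+].[O-]I(=O)(=O)=O
Why: Lemieux–Johnson oxidation: catalytic dihydroxylation of each terminal alkene and periodate cleavage of the diol, with 2,6-lutidine suppressing over-oxidation. The fully etherified ring offers periodate no free phenol, and the sensitive dialdehyde is used without storage.

Step 7
Reactants: 8 2,2'-[2,5-bis(benzyloxy)-3,6-bis(methoxymethoxy)-1,4-phenylene]diacetaldehyde; 9 methyl vinyl ketone
Product: 11 4,4'-[2,5-bis(benzyloxy)-3,6-bis(methoxymethoxy)-1,4-phenylene]bis(cyclohex-2-en-1-one), via bis(5-oxohexanal) Michael adduct 10 (not isolated)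
Conditions: 9 (3 equiv), Et2NSiMe3 (0.4 equiv), MeCN, 60 °C; then KOH (0.5 equiv), nBu4NOH (cat.), THF–H2O, 0 °C to rt
Reagents that add atoms: none
Why: This is a Robinson annulation run on both arms of one molecule: the silylamine turns each CH2CHO arm of 8 into its diethylamine enamine, whose benzylic carbon adds to 9 (Stork enamine Michael addition), and hydrolysis gives the bis(keto aldehyde) 10. Hydroxide then enolises each methyl ketone toward the methyl group and the enolate attacks the aldehyde; both cyclohexenone rings close in the same mode, a 6-(enolendo)-exo-trig aldol addition followed by E1cB loss of water. The closest known reaction type is the amine-mediated Michael addition of arylacetaldehydes and other enolisable aldehydes to methyl vinyl ketone with base-induced cyclodehydration to 4-substituted cyclohex-2-enones. The two new stereocentres (C4 of each enone, the former aldehyde alpha carbons) are set in the Michael step with no controlling element, stay epimerisable in 10 and are deliberately left as a diastereomer mixture because step 8 destroys both. The step needs one C-alkylation per arm, with no self-aldol and no second Michael addition; the flanking benzyloxy and methoxymethoxy groups shield each benzylic carbon and slow enamine formation from the alpha-branched aldehyde of 10, and the para arrangement of the arms excludes any reaction between them. Only the six-membered aldol is open, since attack by the internal ketone alpha carbon or by the aldehyde alpha carbon would close four-membered rings.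

Step 8
Reactants: 11 4,4'-[2,5-bis(benzyloxy)-3,6-bis(methoxymethoxy)-1,4-phenylene]bis(cyclohex-2-en-1-one)
Product: 12 3',6'-bis(benzyloxy)-2',5'-bis(methoxymethoxy)-[1,1':4',1''-terphenyl]-4,4''-diol
Conditions: Pd(O2CCF3)2 (10 mol %), 2-(dimethylamino)pyridine (20 mol %), TsOH·H2O (40 mol %), O2 (1 atm), DMSO, 80 °C
Reagents that add atoms: none
Why: Aerobic dehydrogenation of cyclohexenones to phenols by divalent palladium: palladium enolate formation at C6, beta-hydride elimination to the cross-conjugated dienone and tautomerisation, with O2 reoxidising zerovalent palladium. Both C4 stereocentres vanish and each hydroxyl ends up para to the central ring.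

Step 9
Reactants: 12 3',6'-bis(benzyloxy)-2',5'-bis(methoxymethoxy)-[1,1':4',1''-terphenyl]-4,4''-diol
Product: 13 3',4,4'',6'-tetrakis(benzyloxy)-2',5'-bis(methoxymethoxy)-1,1':4',1''-terphenyl
Conditions: BnBr, K2CO3, DMF, rt
Reagents that add atoms: benzyl bromide, BrCc1ccccc1
Why: Williamson benzylation of the two unhindered outer phenols, so that only the central C1/C4 oxygens are unveiled in the next step.

Step 10
Reactants: 13 3',4,4'',6'-tetrakis(benzyloxy)-2',5'-bis(methoxymethoxy)-1,1':4',1''-terphenyl
Product: 14 3',4,4'',6'-tetrakis(benzyloxy)-[1,1':4',1''-terphenyl]-2',5'-diol
Conditions: conc. HCl (cat.), MeOH–THF, 50 °C, argon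
Reagents that add atoms: none
Why: Acid-catalysed acetal exchange to methanol removes both methoxymethyl groups while benzyl ethers are inert; the hydroquinone 14 is kept under argon and used directly.

Step 11
Reactants: 14 3',4,4'',6'-tetrakis(benzyloxy)-[1,1':4',1''-terphenyl]-2',5'-diol; 15 3-phenylpropanoic acid
Product: 16 3',4,4'',6'-tetrakis(benzyloxy)-5'-hydroxy-[1,1':4',1''-terphenyl]-2'-yl 3-phenylpropanoate
Conditions: 15 (1.0 equiv, slow addition), DCC, DMAP (cat.), CH2Cl2, 0 °C to rt, argon
Reagents that add atoms: none
Why: Steglich esterification with one equivalent of acid; the two hydroxyls are equivalent and remote, so a near-statistical outcome is expected. The cheap acid is used here, and unreacted 14 and doubly acylated material (after saponification) are returned to the step.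

Step 12
Reactants: 17 ethyl (S)-3-hydroxybutanoate
Product: 18 ethyl (S)-3-(benzyloxy)butanoate
Conditions: benzyl 2,2,2-trichloroacetimidate, TfOH (cat.), cyclohexane–CH2Cl2, rt
Reagents that add atoms: benzyl 2,2,2-trichloroacetimidate, N=C(OCc1ccccc1)C(Cl)(Cl)Cl
Why: Acid-catalysed O-benzylation with the trichloroacetimidate needs no base, so the beta-hydroxy ester neither eliminates nor undergoes retro-aldol cleavage. No bond to the stereocentre is broken and the S configuration is retained.

Step 13
Reactants: 18 ethyl (S)-3-(benzyloxy)butanoate
Product: 19 (S)-3-(benzyloxy)butanoic acid
Conditions: LiOH, THF–H2O, 0 °C to rt; then 1 M HCl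
Reagents that add atoms: lithium hydroxide, [Li+].[OH-]
Why: Ester saponification at low temperature; the stereocentre is beta to the carboxylate and is not touched, and the cold, brief exposure limits elimination of benzyl alcohol.

Step 14
Reactants: 16 3',4,4'',6'-tetrakis(benzyloxy)-5'-hydroxy-[1,1':4',1''-terphenyl]-2'-yl 3-phenylpropanoate; 19 (S)-3-(benzyloxy)butanoic acid
Product: 20 3',4,4'',6'-tetrakis(benzyloxy)-5'-[(3-phenylpropanoyl)oxy]-[1,1':4',1''-terphenyl]-2'-yl (S)-3-(benzyloxy)butanoate
Conditions: DCC, DMAP (cat.), CH2Cl2, 0 °C to rt
Reagents that add atoms: none
Why: Steglich esterification of the one remaining, hindered phenol; carbodiimide activation with catalytic DMAP and no added amine base spares the first aryl ester and the beta-benzyloxy group. The S centre is carried in unchanged from 19.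

Step 15
Reactants: 20 3',4,4'',6'-tetrakis(benzyloxy)-5'-[(3-phenylpropanoyl)oxy]-[1,1':4',1''-terphenyl]-2'-yl (S)-3-(benzyloxy)butanoate
Product: 21 3',4,4'',6'-tetrahydroxy-5'-[(3-phenylpropanoyl)oxy]-[1,1':4',1''-terphenyl]-2'-yl (S)-3-hydroxybutanoate (CNP0296884.1)
Conditions: H2 (1 atm), Pd/C, EtOAc–THF, rt; filtration and concentration under argon
Reagents that add atoms: none
Why: Hydrogenolysis of all five benzyl ethers under neutral, aprotic conditions, so the aryl esters are neither transesterified nor shifted to the neighbouring hydroxyls. The carbinol centre is not affected and remains S.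

## Compound list

1 | 2,5-dihydroxy-1,4-benzoquinone | O=C1C=C(O)C(=O)C=C1O | starting material
2 | allyl alcohol (prop-2-en-1-ol) | C=CCO | starting material
3 | 2,5-bis(allyloxy)-1,4-benzoquinone | O=C1C=C(OCC=C)C(=O)C=C1OCC=C | intermediate
4 | 3,6-diallyl-2,5-dihydroxy-1,4-benzoquinone | O=C1C(O)=C(CC=C)C(=O)C(O)=C1CC=C | intermediate
5 | 3,6-diallyl-2,5-bis(benzyloxy)-1,4-benzoquinone | O=C1C(OCc2ccccc2)=C(CC=C)C(=O)C(OCc2ccccc2)=C1CC=C | intermediate
6 | 3,6-diallyl-2,5-bis(benzyloxy)benzene-1,4-diol | Oc1c(OCc2ccccc2)c(CC=C)c(O)c(OCc2ccccc2)c1CC=C | intermediate
7 | 1,4-diallyl-2,5-bis(benzyloxy)-3,6-bis(methoxymethoxy)benzene | COCOc1c(OCc2ccccc2)c(CC=C)c(OCOC)c(OCc2ccccc2)c1CC=C | intermediate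
8 | 2,2'-[2,5-bis(benzyloxy)-3,6-bis(methoxymethoxy)-1,4-phenylene]diacetaldehyde | O=CCc1c(OCOC)c(OCc2ccccc2)c(CC=O)c(OCOC)c1OCc1ccccc1 | intermediate
9 | methyl vinyl ketone (but-3-en-2-one) | C=CC(C)=O | starting material
10 | 2,2'-[2,5-bis(benzyloxy)-3,6-bis(methoxymethoxy)-1,4-phenylene]bis(5-oxohexanal), diastereomer mixture, meso (2R,2'S) isomer drawn | CC(=O)CC[C@H](C=O)c1c(OCOC)c(OCc2ccccc2)c([C@H](C=O)CCC(C)=O)c(OCOC)c1OCc1ccccc1 | intermediate
11 | 4,4'-[2,5-bis(benzyloxy)-3,6-bis(methoxymethoxy)-1,4-phenylene]bis(cyclohex-2-en-1-one), diastereomer mixture, meso (4R,4'S) isomer drawn | O=C1C=C[C@@H](CC1)c1c(OCOC)c(OCc2ccccc2)c([C@H]2CCC(=O)C=C2)c(OCOC)c1OCc1ccccc1 | intermediate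
12 | 3',6'-bis(benzyloxy)-2',5'-bis(methoxymethoxy)-[1,1':4',1''-terphenyl]-4,4''-diol | Oc1ccc(cc1)-c1c(OCOC)c(OCc2ccccc2)c(-c2ccc(O)cc2)c(OCOC)c1OCc1ccccc1 | intermediate
13 | 3',4,4'',6'-tetrakis(benzyloxy)-2',5'-bis(methoxymethoxy)-1,1':4',1''-terphenyl | COCOc1c(OCc2ccccc2)c(-c2ccc(OCc3ccccc3)cc2)c(OCOC)c(OCc2ccccc2)c1-c1ccc(OCc2ccccc2)cc1 | intermediate
14 | 3',4,4'',6'-tetrakis(benzyloxy)-[1,1':4',1''-terphenyl]-2',5'-diol | Oc1c(OCc2ccccc2)c(-c2ccc(OCc3ccccc3)cc2)c(O)c(OCc2ccccc2)c1-c1ccc(OCc2ccccc2)cc1 | intermediate
15 | 3-phenylpropanoic acid | O=C(O)CCc1ccccc1 | starting material
16 | 3',4,4'',6'-tetrakis(benzyloxy)-5'-hydroxy-[1,1':4',1''-terphenyl]-2'-yl 3-phenylpropanoate | Oc1c(-c2ccc(OCc3ccccc3)cc2)c(OCc2ccccc2)c(OC(=O)CCc2ccccc2)c(-c2ccc(OCc3ccccc3)cc2)c1OCc1ccccc1 | intermediate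
17 | ethyl (S)-3-hydroxybutanoate | CCOC(=O)C[C@H](C)O | starting material
18 | ethyl (S)-3-(benzyloxy)butanoate | CCOC(=O)C[C@H](C)OCc1ccccc1 | intermediate
19 | (S)-3-(benzyloxy)butanoic acid | C[C@H](OCc1ccccc1)CC(=O)O | intermediate
20 | 3',4,4'',6'-tetrakis(benzyloxy)-5'-[(3-phenylpropanoyl)oxy]-[1,1':4',1''-terphenyl]-2'-yl (S)-3-(benzyloxy)butanoate | C[C@H](OCc1ccccc1)CC(=O)Oc1c(OCc2ccccc2)c(-c2ccc(OCc3ccccc3)cc2)c(OC(=O)CCc2ccccc2)c(OCc2ccccc2)c1-c1ccc(OCc2ccccc2)cc1 | intermediate
21 | 3',4,4'',6'-tetrahydroxy-5'-[(3-phenylpropanoyl)oxy]-[1,1':4',1''-terphenyl]-2'-yl (S)-3-hydroxybutanoate (CNP0296884.1) | C[C@H](O)CC(=O)Oc1c(O)c(-c2ccc(O)cc2)c(OC(=O)CCc2ccccc2)c(O)c1-c1ccc(O)cc1 | target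

## Step count and risks

Total step count: 15. Longest linear sequence: 13 steps (steps 1 to 11, 14 and 15); steps 12 and 13 form the two-step side branch to 19.

**Step 7 (key step).** The most likely failure is incomplete or sluggish Michael addition at the benzylic carbons, which are hindered by two ortho oxygens. The free aldehyde groups of 8 would then be consumed by self-aldol oligomerisation, and 9 would polymerise under amine catalysis. A second failure is annulation of one arm only. Fallback: from 8, condensation with pyrrolidine (K2CO3, toluene) should give the isolable bis(pyrrolidine enamine) F1, in which no free aldehyde remains. Treating stoichiometric F1 with 9 in MeCN, then hydrolysing and cyclodehydrating in buffered aqueous acetic acid (AcOH, NaOAc), would pass through 10 and rejoin the route at 11.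

**Step 11.** The concern is over-acylation together with unreacted diol. Nothing distinguishes the two hydroxyls, so the distribution of products is governed by statistics, and the electron-rich hydroquinone can also be lost by air oxidation during the slow addition. Fallback: from 14, deliberate oxidation (Ag2O, CH2Cl2) should give the quinone F2. Commercial 3-phenylpropanal and an N-heterocyclic carbene catalyst (1,3-dimesitylimidazolium chloride, DBU, THF) would then reduce the quinone by two electrons through the Breslow intermediate. The acyl azolium so formed acylates the hydroquinone monoanion, a monoacylation known for 1,4-naphthoquinones and ortho-quinones. One reduction event delivers one acyl group, so double acylation is excluded; the sequence returns to the route at 16.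

**Step 8.** The acid co-catalyst and the water formed at 80 °C may cause partial loss of the methoxymethyl groups. The dehydrogenation may also stall after one ring. Fallback: from 11, kinetic enolisation and silylation (LiN(SiMe3)2, Me3SiCl, THF, −78 °C) should give the bis(trimethylsilyl dienol ether) F3. Saegusa–Ito oxidation (Pd(OAc)2, MeCN, rt) would convert it under non-acidic conditions into the bis(cyclohexa-2,5-dienone) F4, which tautomerises spontaneously and rejoins the route at 12.

**Step 15.** Once the C2/C5 hydroxyls are free, acyl migration to them through a cyclic ortho-acid intermediate can occur on the catalyst surface or during work-up. The liberated hydroquinone may also oxidise in air, and the two hindered central benzyl ethers may cleave slowly. Fallback: from 20, Lewis-acid debenzylation with BCl3 and pentamethylbenzene as cation scavenger (CH2Cl2, −78 °C) removes aryl and alkyl benzyl ethers without hydrogen, without a heterogeneous catalyst and under acidic conditions in which phenoxide-mediated acyl shift is suppressed; it returns directly at 21.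

**Step 1.** Etherification may be incomplete because water is not removed efficiently, which would leave the mono(allyl ether). Rearrangement may also begin prematurely in the acidic medium, after which the freed enol hydroxyl would be etherified again. Fallback: from 1, neutralisation (NaOH) and precipitation with AgNO3 should give the disilver salt F5. Alkylation of F5 with allyl bromide in benzene at rt would give 3 without acid or heat; any C-allylated material formed alongside converges on 4 in step 2.

## Further compounds

F1 | step 7 | 1,1'-{[2,5-bis(benzyloxy)-3,6-bis(methoxymethoxy)-1,4-phenylene]di[(E)-ethene-2,1-diyl]}dipyrrolidine (bis(pyrrolidine enamine) of 8) | C1CCN(C1)/C=C/c1c(OCOC)c(OCc2ccccc2)c(/C=C/N2CCCC2)c(OCOC)c1OCc1ccccc1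
F2 | step 11 | 2,5-bis(benzyloxy)-3,6-bis[4-(benzyloxy)phenyl]-1,4-benzoquinone | O=C1C(OCc2ccccc2)=C(c2ccc(OCc3ccccc3)cc2)C(=O)C(OCc2ccccc2)=C1c1ccc(OCc2ccccc2)cc1
F3 | step 8 | bis(trimethylsilyl dienol ether) of 11: 1,4-bis[4-(trimethylsilyloxy)cyclohexa-2,4-dien-1-yl]-2,5-bis(benzyloxy)-3,6-bis(methoxymethoxy)benzene, diastereomer mixture, meso isomer drawn | C[Si](C)(C)OC1=CC[C@H](C=C1)c1c(OCOC)c(OCc2ccccc2)c([C@H]2CC=C(O[Si](C)(C)C)C=C2)c(OCOC)c1OCc1ccccc1
F4 | step 8 | 4,4'-[2,5-bis(benzyloxy)-3,6-bis(methoxymethoxy)-1,4-phenylene]bis(cyclohexa-2,5-dien-1-one) | O=C1C=CC(C=C1)c1c(OCOC)c(OCc2ccccc2)c(C2C=CC(=O)C=C2)c(OCOC)c1OCc1ccccc1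
F0 | step 15 | none | none
F5 | step 1 | disilver salt of 2,5-dihydroxy-1,4-benzoquinone | [Ag+].[Ag+].[O-]C1=CC(=O)C([O-])=CC1=O
A1 | alternative 1 | 3',4,4'',6'-tetrakis(benzyloxy)-5'-hydroxy-[1,1':4',1''-terphenyl]-2'-yl 3-phenylpropanoate (identical with 16) | Oc1c(-c2ccc(OCc3ccccc3)cc2)c(OCc2ccccc2)c(OC(=O)CCc2ccccc2)c(-c2ccc(OCc3ccccc3)cc2)c1OCc1ccccc1
A2 | alternative 1 | racemic 2-(benzyloxy)-1-{(Z)-2-(benzyloxy)-1-[4-(benzyloxy)phenyl]ethenyl}-3-[4-(benzyloxy)phenyl]-4-oxocyclobut-2-en-1-yl 3-phenylpropanoate | O=C1C(c2ccc(OCc3ccccc3)cc2)=C(OCc2ccccc2)C1(OC(=O)CCc1ccccc1)\C(=C/OCc1ccccc1)c1ccc(OCc2ccccc2)cc1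
A3 | alternative 2 | atromentin (2,5-dihydroxy-3,6-bis(4-hydroxyphenyl)-1,4-benzoquinone) | O=C1C(O)=C(c2ccc(O)cc2)C(=O)C(O)=C1c1ccc(O)cc1
A4 | alternative 2 | 4-hydroxyphenylpyruvic acid | O=C(O)C(=O)Cc1ccc(O)cc1
A5 | alternative 3 | 3',4,4'',6'-tetrakis(benzyloxy)-5'-[(3-phenylpropanoyl)oxy]-[1,1':4',1''-terphenyl]-2'-yl (S)-3-(benzyloxy)butanoate (identical with 20) | C[C@H](OCc1ccccc1)CC(=O)Oc1c(OCc2ccccc2)c(-c2ccc(OCc3ccccc3)cc2)c(OC(=O)CCc2ccccc2)c(OCc2ccccc2)c1-c1ccc(OCc2ccccc2)cc1
A6 | alternative 3 | (S)-3-(benzyloxy)-1-[3',4,4'',6'-tetrakis(benzyloxy)-5'-(3-phenylpropanoyl)-[1,1':4',1''-terphenyl]-2'-yl]butan-1-one | C[C@H](OCc1ccccc1)CC(=O)c1c(OCc2ccccc2)c(-c2ccc(OCc3ccccc3)cc2)c(C(=O)CCc2ccccc2)c(OCc2ccccc2)c1-c1ccc(OCc2ccccc2)cc1
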